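## Retrosynthetic overview

1. Kuwanon J (20) ⇐ hepta-MOM ether 18, by a non-acidic silyl-transfer removal of the seven MOM groups.
2. 18 ⇐ chalcone 11 + dienyl chalcone 17. The cyclohexene is closed by a photoreductive radical-anion [4+2] union under a chiral Sc(OTf)3–PyBOX complex: C5–C6 forms first by addition of the chalcone β-radical to the diene terminus, then C3–C4 by allyl radical/enolate closure. All three stereocentres are set here.
3. 11 ⇐ ketone 6 + aldehyde 9, and 17 ⇐ ketone 15 + aldehyde 9, both by Claisen–Schmidt condensation.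
4. 6 ⇐ resacetophenone 3 (C-prenylation, 4-O-MOM); 15 ⇐ 3 (C3 iodination, MOM, Heck reaction with isoprene); 9 ⇐ resorcinol (Vilsmeier–Haack formylation, MOM).
5. Ring order: the four benzene rings A–D all come from resorcinol 1; the cyclohexene is the only ring that is made (step 11).

The ligand in step 11 has to expose the face of the bound chalcone that leads to 5S; the enantiomer that does so is chosen from the result of the first run.

Locants used below: in the cyclohexene, C1 carries the methyl group, C1=C2 is the double bond, C3 carries ring C, C4 the aroyl group (ring A) and C5 ring B; ring D is the aryl group of the remaining enone. The target is 3S,4R,5S, with C3/C4 cis and C4/C5 trans.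

## Route

Step 1
Reactants: 1 resorcinol; 2 acetic acid
Product: 3 1-(2,4-dihydroxyphenyl)ethanone (resacetophenone)
Conditions: ZnCl2 (1.5 equiv), AcOH, 140 °C, 20 min
Reagents that add atoms: none
Why: Nencki reaction (ZnCl2-promoted Friedel–Crafts C-acylation with acetic acid) goes at C4 of resorcinol, ortho and para to the two hydroxyls; no stereocentre is formed.

Step 2
Reactants: 3 resacetophenone; 4 prenyl bromide (1-bromo-3-methylbut-2-ene)
Product: 5 1-[2,4-dihydroxy-3-(3-methylbut-2-enyl)phenyl]ethanone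
Conditions: prenyl bromide (1.0 equiv), 10% aq KOH, 0 °C to rt, 16 h
Reagents that add atoms: none
Why: Phenoxide C-alkylation (C-prenylation) in water puts the allyl group mainly on C3 between the two oxygens (about 30–40% expected; the 5-prenyl and O-prenyl isomers are removed by chromatography); no stereocentre is formed.

Step 3
Reactants: 5 3-prenylresacetophenone
Product: 6 1-[2-hydroxy-4-(methoxymethoxy)-3-(3-methylbut-2-enyl)phenyl]ethanone
Conditions: MOMCl (1.2 equiv), K2CO3 (2 equiv), acetone, rt, 4 h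
Reagents that add atoms: chloromethyl methyl ether (MOMCl), COCCl
Why: Williamson-type acetal formation occurs only at the 4-OH because the 2-OH is held in a hydrogen bond to the ketone, and this free 2-OH is kept as the binding site for the catalyst in step 11.

Step 4
Reactants: 1 resorcinol
Product: 8 2,4-dihydroxybenzaldehyde, via aryl iminium chloride 7 (not isolated)
Conditions: POCl3 (1.2 equiv), DMF (1.3 equiv), MeCN, −15 °C to rt; then H2O, 50 °C
Reagents that add atoms: N,N-dimethylformamide, CN(C)C=O (formyl carbon); water, O (aldehyde oxygen); phosphoryl chloride, O=P(Cl)(Cl)Cl (chloride of 7 only)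
Why: Vilsmeier–Haack formylation: the chloroiminium ion attacks resorcinol at C4 and the precipitated aryl iminium salt is hydrolysed by warm water; no stereocentre is formed.

Step 5
Reactants: 8 2,4-dihydroxybenzaldehyde
Product: 9 2,4-bis(methoxymethoxy)benzaldehyde
Conditions: MOMCl (3 equiv), K2CO3 (4 equiv), acetone, reflux, 6 h
Reagents that add atoms: chloromethyl methyl ether (MOMCl), COCCl
Why: Williamson-type MOM acetal formation on both phenols with excess reagent at reflux makes the aldehyde stable to the hydroxide of steps 6 and 10; no stereocentre is formed.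

Step 6
Reactants: 6 prenyl ketone; 9 bis-MOM aldehyde
Product: 11 (E)-3-[2,4-bis(methoxymethoxy)phenyl]-1-[2-hydroxy-4-(methoxymethoxy)-3-(3-methylbut-2-enyl)phenyl]prop-2-en-1-one, via aldol adduct 10 (not isolated)
Conditions: 50% aq KOH (10 equiv), EtOH, rt, 36 h; then AcOH to pH 6
Reagents that add atoms: none
Why: Claisen–Schmidt (crossed aldol) condensation: the enolate of 6 adds to the non-enolisable aldehyde 9 and the aldol 10 loses water by E1cB to the favoured E-enone, with the MOM acetals and the prenyl group untouched by base.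

Step 7
Reactants: 3 resacetophenone
Product: 12 1-(2,4-dihydroxy-3-iodophenyl)ethanone
Conditions: I2 (0.4 equiv), HIO3 (0.2 equiv), EtOH/H2O 4:1, 35 °C, 2 h
Reagents that add atoms: iodine, I-I; iodic acid, OI(=O)=O
Why: Electrophilic aromatic iodination with the iodine/iodic acid couple (all iodine is used) goes mainly to C3 between the two hydroxyls, and the minor 5-iodo isomer is removed by crystallisation; no stereocentre is formed.

Step 8
Reactants: 12 3-iodoresacetophenone
Product: 13 1-[3-iodo-2,4-bis(methoxymethoxy)phenyl]ethanone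
Conditions: NaH (2.4 equiv), MOMCl (2.6 equiv), DMF, 0 °C to rt, 3 h
Reagents that add atoms: chloromethyl methyl ether (MOMCl), COCCl
Why: Williamson-type double protection via the sodium phenoxides caps both oxygens next to the iodide, so that no phenoxide can trap the allylpalladium intermediate of step 9 as a dihydrobenzofuran and so that 17 has no free 2'-OH to compete for the scandium catalyst in step 11.

Step 9
Reactants: 13 iodo ketone; 14 isoprene (2-methylbuta-1,3-diene)
Product: 15 1-{2,4-bis(methoxymethoxy)-3-[(E)-3-methylbuta-1,3-dienyl]phenyl}ethanone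
Conditions: isoprene (10 equiv), Pd(OAc)2 (5 mol%), Bu4NCl (1 equiv), K2CO3 (2.5 equiv), DMF, 80 °C, sealed tube, 16 h
Reagents that add atoms: none
Why: Mizoroki–Heck reaction with a 1,3-diene: the arylpalladium species (formed from zerovalent palladium and 13) adds to the unsubstituted vinyl terminus of isoprene, and β-hydride elimination from the allylpalladium intermediate gives the conjugated E-1-aryl-3-methylbuta-1,3-diene.

Step 10
Reactants: 15 dienyl ketone; 9 bis-MOM aldehyde
Product: 17 (E)-1-{2,4-bis(methoxymethoxy)-3-[(E)-3-methylbuta-1,3-dienyl]phenyl}-3-[2,4-bis(methoxymethoxy)phenyl]prop-2-en-1-one, via aldol adduct 16 (not isolated)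
Conditions: 50% aq KOH (10 equiv), EtOH, rt, 24 h, dark; then AcOH to pH 6
Reagents that add atoms: none
Why: Claisen–Schmidt condensation as in step 6 gives the E-enone, and the diene and the MOM acetals are stable to hydroxide.

Step 11
Reactants: 11 chalcone with free 2'-OH; 17 dienyl chalcone (1.5 equiv)
Product: 18 hepta-MOM kuwanon J: (3S,4R,5S)-1-methylcyclohexene with ring C (2,6-bis-MOM-oxy-3-[(E)-3-(2,4-bis-MOM-oxyphenyl)acryloyl]phenyl) on C3 and the 2-hydroxy-4-MOM-oxy-3-prenylbenzoyl group on C4 and the 2,4-bis-MOM-oxyphenyl group on C5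
Conditions: Ru(bpy)3(PF6)2 (2.5 mol%), Sc(OTf)3 (10 mol%), 2,6-bis(4-tert-butyl-4,5-dihydrooxazol-2-yl)pyridine (15 mol%, the enantiomer that furnishes the (3S,4R,5S) adduct), i-Pr2NEt (0.5 equiv), MeCN/i-PrOAc 1:3, blue LED (450 nm), 20 °C, degassed, 24 h
Reagents that add atoms: none
Why: Proposed new method: a radical-anion (electron-transfer-initiated) stepwise [4+2] cycloaddition under chiral Lewis acid control, in which only 11 chelates the trivalent scandium–PyBOX complex through its 2'-O/C=O unit and is reduced by photogenerated monovalent ruthenium to a bound radical anion with spin at the benzylic β-carbon; this radical adds to the CH2 terminus of the diene of 17 on the face left open by the tert-butyl groups (C5–C6 bond, sets C5), the allyl radical/scandium enolate pair then closes at C3 through the compact endo arrangement (C3–C4 bond, C3/C4 cis, C4/C5 trans from the E-enone) and the product ketyl passes its electron to the next bound chalcone, with the all-trans isomer removed by chromatography; the closest known reactions are the racemic electron-transfer-initiated [4+2] cycloadditions of 2'-hydroxychalcones with 1-aryl-3-methylbutadienes (monovalent cobalt, ZnI2, borohydride) and the enantioselective Sc(OTf)3–PyBOX/Ru(bpy)3 photocycloadditions of 2'-hydroxychalcones with dienes.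

Step 12
Reactants: 18 hepta-MOM kuwanon J
Product: 20 kuwanon J (target; 3S 4R 5S), via octakis(trimethylsilyl) ether 19 (not isolated)
Conditions: TMSOTf (20 equiv), 2,2'-bipyridyl (30 equiv), MeCN, 0 °C to rt, 2 h; then H2O/THF, rt
Reagents that add atoms: trimethylsilyl trifluoromethanesulfonate, C[Si](C)(C)OS(=O)(=O)C(F)(F)F (silyl groups of 19 only; nothing but hydrogen is added to 20)
Why: Silyl-triflate-mediated acetal exchange (aryl MOM ether to aryl silyl ether, buffered by bipyridyl) followed by hydrolysis of the Si–O bonds removes all seven MOM groups without free Brønsted acid, which spares the acid-labile cis,trans adduct (ketalisation, chroman formation), the prenyl group and the enone, and does not touch the three stereocentres.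

## Compound list

1 | resorcinol | Oc1cccc(O)c1 | starting material
2 | acetic acid | CC(=O)O | starting material
3 | 1-(2,4-dihydroxyphenyl)ethanone | CC(=O)c1ccc(O)cc1O | intermediate
4 | prenyl bromide | CC(C)=CCBr | starting material
5 | 1-[2,4-dihydroxy-3-(3-methylbut-2-enyl)phenyl]ethanone | CC(=O)c1ccc(O)c(CC=C(C)C)c1O | intermediate
6 | 1-[2-hydroxy-4-(methoxymethoxy)-3-(3-methylbut-2-enyl)phenyl]ethanone | CC(=O)c1ccc(OCOC)c(CC=C(C)C)c1O | intermediate
7 | [(2,4-dihydroxyphenyl)methylidene]dimethylammonium chloride | C[N+](C)=Cc1ccc(O)cc1O.[Cl-] | intermediate (not isolated)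
8 | 2,4-dihydroxybenzaldehyde | O=Cc1ccc(O)cc1O | intermediate
9 | 2,4-bis(methoxymethoxy)benzaldehyde | COCOc1ccc(C=O)c(OCOC)c1 | intermediate
10 | 3-[2,4-bis(methoxymethoxy)phenyl]-3-hydroxy-1-[2-hydroxy-4-(methoxymethoxy)-3-(3-methylbut-2-enyl)phenyl]propan-1-one (racemic) | CC(C)=CCc1c(OCOC)ccc(C(=O)CC(O)c2ccc(OCOC)cc2OCOC)c1O | intermediate (not isolated)
11 | (E)-3-[2,4-bis(methoxymethoxy)phenyl]-1-[2-hydroxy-4-(methoxymethoxy)-3-(3-methylbut-2-enyl)phenyl]prop-2-en-1-one | CC(C)=CCc1c(OCOC)ccc(C(=O)/C=C/c2ccc(OCOC)cc2OCOC)c1O | intermediate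
12 | 1-(2,4-dihydroxy-3-iodophenyl)ethanone | CC(=O)c1ccc(O)c(I)c1O | intermediate
13 | 1-[3-iodo-2,4-bis(methoxymethoxy)phenyl]ethanone | CC(=O)c1ccc(OCOC)c(I)c1OCOC | intermediate
14 | isoprene | C=CC(C)=C | starting material
15 | 1-{2,4-bis(methoxymethoxy)-3-[(E)-3-methylbuta-1,3-dienyl]phenyl}ethanone | CC(=O)c1ccc(OCOC)c(/C=C/C(C)=C)c1OCOC | intermediate
16 | 1-{2,4-bis(methoxymethoxy)-3-[(E)-3-methylbuta-1,3-dienyl]phenyl}-3-[2,4-bis(methoxymethoxy)phenyl]-3-hydroxypropan-1-one (racemic) | C=C(C)/C=C/c1c(OCOC)ccc(C(=O)CC(O)c2ccc(OCOC)cc2OCOC)c1OCOC | intermediate (not isolated)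
17 | (E)-1-{2,4-bis(methoxymethoxy)-3-[(E)-3-methylbuta-1,3-dienyl]phenyl}-3-[2,4-bis(methoxymethoxy)phenyl]prop-2-en-1-one | C=C(C)/C=C/c1c(OCOC)ccc(C(=O)/C=C/c2ccc(OCOC)cc2OCOC)c1OCOC | intermediate
18 | hepta-MOM kuwanon J, (3S,4R,5S), C3/C4 cis, C4/C5 trans, 2'-OH of ring A free | CC(C)=CCc1c(OCOC)ccc(C(=O)[C@H]2[C@@H](c3c(OCOC)ccc(C(=O)/C=C/c4ccc(OCOC)cc4OCOC)c3OCOC)C=C(C)C[C@@H]2c2ccc(OCOC)cc2OCOC)c1O | intermediate
19 | octakis(trimethylsilyl) ether of kuwanon J, (3S,4R,5S) | CC(C)=CCc1c(O[Si](C)(C)C)ccc(C(=O)[C@H]2[C@@H](c3c(O[Si](C)(C)C)ccc(C(=O)/C=C/c4ccc(O[Si](C)(C)C)cc4O[Si](C)(C)C)c3O[Si](C)(C)C)C=C(C)C[C@@H]2c2ccc(O[Si](C)(C)C)cc2O[Si](C)(C)C)c1O[Si](C)(C)C | intermediate (not isolated)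
20 | kuwanon J, (3S,4R,5S) | CC(C)=CCc1c(O)ccc(C(=O)[C@H]2[C@@H](c3c(O)ccc(C(=O)/C=C/c4ccc(O)cc4O)c3O)C=C(C)C[C@@H]2c2ccc(O)cc2O)c1O | target

## Step count and risks

Total step count: 12. Longest linear sequence: 7 steps (1, 7, 8, 9, 10, 11, 12).

Most likely to fail, first: step 11. Enantiocontrol of a radical-anion [4+2] by the scandium–PyBOX complex is not established, and the cis/trans ratio at C3 may be modest. Fallback: start again from 11 and 17 and give up catalyst control. The ground-state electron-transfer variant (CoI2 10 mol%, 1,10-phenanthroline 10 mol%, ZnI2 50 mol%, Bu4NBH4 30 mol%, CH2Cl2, 40 °C; monovalent cobalt as the electron source) gives, after removal of the all-trans isomer, the cis,trans adduct as the racemate F1. Preparative chromatography on an amylose tris(3,5-dimethylphenylcarbamate) phase separates the two mirror-image forms, and the 3S,4R,5S form is 18, where the route is rejoined.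

Second: step 9. The iodide of 13 sits between two ortho substituents, and isoprene can also be arylated at its other terminus. Fallback: from 13, replace the Heck reaction by a Suzuki–Miyaura coupling. Hydroboration of 2-methylbut-1-en-3-yne F2 with pinacolborane (Cp2Zr(H)Cl 5 mol%, Et3N 10 mol%, neat, 60 °C) gives the E-dienylboronate F3 with the diene geometry already fixed. F3 couples with 13 (Pd(OAc)2 3 mol%, SPhos 6 mol%, K3PO4, toluene/H2O, 80 °C) to give 15, where the route is rejoined.

Third: step 12. Seven MOM groups must leave a product that ketalises and cyclises under acid. Fallback: change the protecting groups before the ring is made, setting out from 11 and 13.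
- 11 is deprotected at the stable chalcone stage (3 M HCl, MeOH, 50 °C) to morachalcone A F4 and acetylated (Ac2O, pyridine, 0 °C; the chelated 2'-OH stays free) to the triacetate F5.
- 13 and 9 are condensed (KOH, EtOH/H2O, rt) to the iodochalcone F6, which is deprotected (3 M HCl, MeOH, 50 °C) to the tetrahydroxy iodochalcone F7 and peracetylated (Ac2O, Et3N, DMAP, CH2Cl2) to the tetraacetate F8.
- The Heck reaction of F8 with 14 (Pd(OAc)2, NaOAc, Bu4NCl, DMF, 80 °C) gives the dienyl chalcone tetraacetate F9.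
- F5 and F9 are joined under the conditions of step 11 to the heptaacetate adduct F10, and K2CO3 in MeOH at 0 °C removes the seven acetates without any acid to give 20, where the route is rejoined.

## Further compounds

F1 | step 11 | racemic hepta-MOM kuwanon J (1:1 mixture of 18 and its mirror image) | CC(C)=CCc1c(OCOC)ccc(C(=O)[C@H]2[C@@H](c3c(OCOC)ccc(C(=O)/C=C/c4ccc(OCOC)cc4OCOC)c3OCOC)C=C(C)C[C@@H]2c2ccc(OCOC)cc2OCOC)c1O.CC(C)=CCc1c(OCOC)ccc(C(=O)[C@@H]2[C@H](c3c(OCOC)ccc(C(=O)/C=C/c4ccc(OCOC)cc4OCOC)c3OCOC)C=C(C)C[C@H]2c2ccc(OCOC)cc2OCOC)c1O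
F2 | step 9 | 2-methylbut-1-en-3-yne (bought) | C=C(C)C#C
F3 | step 9 | (E)-4,4,5,5-tetramethyl-2-(3-methylbuta-1,3-dienyl)-1,3,2-dioxaborolane | C=C(C)/C=C/B1OC(C)(C)C(C)(C)O1
F4 | step 12 | morachalcone A | CC(C)=CCc1c(O)ccc(C(=O)/C=C/c2ccc(O)cc2O)c1O
F5 | step 12 | morachalcone A 4',2,4-triacetate (2'-OH free) | CC(C)=CCc1c(OC(C)=O)ccc(C(=O)/C=C/c2ccc(OC(C)=O)cc2OC(C)=O)c1O
F6 | step 12 | (E)-3-[2,4-bis(methoxymethoxy)phenyl]-1-[3-iodo-2,4-bis(methoxymethoxy)phenyl]prop-2-en-1-one | COCOc1ccc(/C=C/C(=O)c2ccc(OCOC)c(I)c2OCOC)c(OCOC)c1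
F7 | step 12 | (E)-1-(2,4-dihydroxy-3-iodophenyl)-3-(2,4-dihydroxyphenyl)prop-2-en-1-one | Oc1ccc(/C=C/C(=O)c2ccc(O)c(I)c2O)c(O)c1
F8 | step 12 | tetraacetate of F7 | CC(=O)Oc1ccc(/C=C/C(=O)c2ccc(OC(C)=O)c(I)c2OC(C)=O)c(OC(C)=O)c1
F9 | step 12 | (E)-1-{2,4-diacetoxy-3-[(E)-3-methylbuta-1,3-dienyl]phenyl}-3-(2,4-diacetoxyphenyl)prop-2-en-1-one | C=C(C)/C=C/c1c(OC(C)=O)ccc(C(=O)/C=C/c2ccc(OC(C)=O)cc2OC(C)=O)c1OC(C)=O
F10 | step 12 | kuwanon J heptaacetate, (3S,4R,5S), 2'-OH of ring A free | CC(C)=CCc1c(OC(C)=O)ccc(C(=O)[C@H]2[C@@H](c3c(OC(C)=O)ccc(C(=O)/C=C/c4ccc(OC(C)=O)cc4OC(C)=O)c3OC(C)=O)C=C(C)C[C@@H]2c2ccc(OC(C)=O)cc2OC(C)=O)c1O
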